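**Assumption:** the target has no stereocentre or stereoaxis, so it is a single achiral compound and no stereocontrol is needed. Heptylzinc bromide is taken as the commercial 0.5 M THF solution.

## Retrosynthetic overview

1. Target 9 comes from Pinnick oxidation of depside aldehyde 8; the B-ring CHO serves as a latent CO2H, so no protecting groups are used.
2. 8 is cut at the depside C(acyl)–O bond: dehydrogenative coupling of the formyl C–H of salicylaldehyde 5 with the phenol O–H of 7 (new Rh(III) method).
3. 5 and 7 are the two regioisomeric formylation products (ortho and para to OH) of one phenol, 3.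
4. 3 comes from Negishi alkylation of 3-bromo-5-methoxyphenol 1 with heptylzinc bromide 2.
5. No ring is formed; both benzene rings are bought in 1.

## Route

Step 1
Reactants: 1 3-bromo-5-methoxyphenol; 2 heptylzinc bromide (2.3 equiv)
Product: 3 3-heptyl-5-methoxyphenol
Conditions: Pd(OAc)2 (2 mol %), SPhos (4 mol %), THF, 25 → 50 °C; aq. NH4Cl
Reagents that add atoms: none
Why: Negishi sp2–sp3 cross-coupling, in which a primary alkylzinc halide with Pd/SPhos couples faster than it is protonated by the free phenol, and the extra equivalent covers the O–H.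

Step 2
Reactants: 3 3-heptyl-5-methoxyphenol
Product: 5 2-heptyl-6-hydroxy-4-methoxybenzaldehyde, via salicyl alcohol magnesium salt 4 (not isolated)
Conditions: MgCl2 (1.5 equiv), Et3N (3.75 equiv), (CH2O)n (6.8 equiv), MeCN, reflux; then 1 M HCl
Reagents that add atoms: paraformaldehyde (as formaldehyde), C=O
Why: Casnati–Skattebøl magnesium-phenoxide ortho-formylation delivers formaldehyde only ortho to OH, and of the two ortho sites the one para to OMe (between OH and heptyl) is electronically favoured over the site between the two oxygens; the hydroxymethyl intermediate is oxidised in the flask by hydride transfer to a second formaldehyde.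

Step 3
Reactants: 3 3-heptyl-5-methoxyphenol
Product: 7 2-heptyl-4-hydroxy-6-methoxybenzaldehyde, via aryl iminium chloride 6 (not isolated)
Conditions: POCl3 (1.5 equiv), DMF (5 equiv), MeCN, 0 °C → rt; then H2O, 50 °C
Reagents that add atoms: N,N-dimethylformamide, CN(C)C=O; water, O
Why: Vilsmeier–Haack formylation of a free 3-alkoxyphenol goes mainly para to OH (here the carbon between heptyl and OMe), and the minor ortho isomer is compound 5 itself, which is separated easily (chelated, non-polar) and added to the step 2 material.

Step 4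
Reactants: 5 2-heptyl-6-hydroxy-4-methoxybenzaldehyde (1.0 equiv); 7 2-heptyl-4-hydroxy-6-methoxybenzaldehyde (1.2 equiv)
Product: 8 4-formyl-3-heptyl-5-methoxyphenyl 2-heptyl-6-hydroxy-4-methoxybenzoate
Conditions: [Cp*RhCl2]2 (2.5 mol %), AgSbF6 (10 mol %), PivOH (20 mol %), Ag2CO3 (1.2 equiv), 4 Å MS, DCE, 70 °C, N2, dark
Reagents that add atoms: none
Why: Proposed new method: a Cp*Rh(III)-catalysed, hydroxyl-directed dehydrogenative C(acyl)–O coupling of a salicylaldehyde with a phenol, in which 5 binds Rh through its phenoxide, pivalate-assisted cleavage of the chelated formyl C–H gives a five-membered acyl(aryloxo)rhodacycle, the unhindered and more acidic 4-OH of 7 enters as aryloxide, C(acyl)–O reductive elimination (possibly Ag(I)-induced) releases 8 and Rh(I), and Ag2CO3 reoxidises Rh(I) while carbonate takes up both protons; the CHO of 7 has no ortho-OH and so cannot be activated, and the OH groups of 5 and 8 are chelated and hindered, so cross-coupling should beat self-esterification; the closest known reaction types are Rh(III)-catalysed OH-directed formyl C–H functionalisation of salicylaldehydes (oxidative annulation with alkynes to chromones, C–N coupling to salicylamides) and capture of aroyl–Rh(III) by alcohols in oxidative carbonylation, whereas intermolecular acyl–O coupling with a phenol has not been shown.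

Step 5
Reactants: 8 4-formyl-3-heptyl-5-methoxyphenyl 2-heptyl-6-hydroxy-4-methoxybenzoate
Product: 9 2-heptyl-4-[(2-heptyl-6-hydroxy-4-methoxybenzoyl)oxy]-6-methoxybenzoic acid (target)
Conditions: NaClO2 (3 equiv), NaH2PO4 (3 equiv), 2-methyl-2-butene (20 equiv), t-BuOH/THF/H2O, 0 °C → rt
Reagents that add atoms: sodium chlorite, [Na+].[O-]Cl=O
Why: Pinnick (Lindgren) oxidation converts even 2,6-disubstituted aryl aldehydes to acids at pH 3–4, where the depside ester and the chelated phenol survive and the alkene scavenger removes HOCl before it can chlorinate the electron-rich rings.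

## Compound list

1 | 3-bromo-5-methoxyphenol | COc1cc(O)cc(Br)c1 | starting material
2 | heptylzinc bromide | CCCCCCC[Zn]Br | starting material
3 | 3-heptyl-5-methoxyphenol | CCCCCCCc1cc(O)cc(OC)c1 | intermediate
4 | 3-heptyl-2-(hydroxymethyl)-5-methoxyphenol (present in the flask as its magnesium phenoxide, not isolated) | CCCCCCCc1cc(OC)cc(O)c1CO | intermediate
5 | 2-heptyl-6-hydroxy-4-methoxybenzaldehyde | CCCCCCCc1cc(OC)cc(O)c1C=O | intermediate
6 | (2-heptyl-4-hydroxy-6-methoxybenzylidene)dimethyliminium chloride (not isolated) | CCCCCCCc1cc(O)cc(OC)c1C=[N+](C)C.[Cl-] | intermediate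
7 | 2-heptyl-4-hydroxy-6-methoxybenzaldehyde | CCCCCCCc1cc(O)cc(OC)c1C=O | intermediate
8 | 4-formyl-3-heptyl-5-methoxyphenyl 2-heptyl-6-hydroxy-4-methoxybenzoate | CCCCCCCc1cc(OC)cc(O)c1C(=O)Oc1cc(CCCCCCC)c(C=O)c(OC)c1 | intermediate
9 | 2-heptyl-4-[(2-heptyl-6-hydroxy-4-methoxybenzoyl)oxy]-6-methoxybenzoic acid (CNP0128141.0) | CCCCCCCc1cc(OC)cc(O)c1C(=O)Oc1cc(CCCCCCC)c(C(=O)O)c(OC)c1 | target

## Step count and risks

Total step count: 5. Longest linear sequence: 4 (steps 1, 2 or 3, 4, 5).

The three steps most likely to fail:

**Step 4 (proposed new coupling).** The acyl rhodacycle may decarbonylate, be captured by carboxylate, or simply not undergo C–O reductive elimination. The fallback sets out from 5 and comes back at 8. Pinnick oxidation of 5 (NaClO2, NaH2PO4, 2-methyl-2-butene) gives 2-heptyl-6-hydroxy-4-methoxybenzoic acid F1. F1 is then condensed with 7 by trifluoroacetic anhydride in toluene at room temperature, through 2-heptyl-6-hydroxy-4-methoxybenzoic trifluoroacetic anhydride F2, to give 8. This is the established depside condensation of a free ortho-hydroxy acid with a para-hydroxybenzaldehyde and costs one extra step.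

**Step 3 (para versus ortho formylation).** If the para isomer 7 is not the main product, regiochemistry is fixed by symmetry and chelation instead. The fallback sets out from 3 and comes back at 7. BBr3 in CH2Cl2 demethylates 3 to 5-heptylbenzene-1,3-diol F3. Vilsmeier formylation of this symmetric resorcinol proceeds through (2-heptyl-4,6-dihydroxybenzylidene)dimethyliminium chloride F4 to 2-heptyl-4,6-dihydroxybenzaldehyde F5. Allyl bromide with KHCO3 in acetone alkylates only the non-chelated 4-OH to give 4-(allyloxy)-2-heptyl-6-hydroxybenzaldehyde F6. MeI with K2CO3 in DMF methylates the chelated OH to give 4-(allyloxy)-2-heptyl-6-methoxybenzaldehyde F7. Pd(PPh3)4 with morpholine in THF removes the allyl group to give 7.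

**Step 2 (ortho site selection).** Formylation could occur between OH and OMe instead of between OH and heptyl. The fallback sets out from 3 and comes back at 5. MeI with K2CO3 in acetone gives 1-heptyl-3,5-dimethoxybenzene F8. Vilsmeier formylation, through (2-heptyl-4,6-dimethoxybenzylidene)dimethyliminium chloride F9, gives 2-heptyl-4,6-dimethoxybenzaldehyde F10; the only other ring position lies between the two methoxy groups and is disfavoured. BCl3 in CH2Cl2 at −78 → 0 °C cleaves only the methoxy group ortho to the carbonyl (chelation control) to give 5.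

## Further compounds

F1 | step 4 | 2-heptyl-6-hydroxy-4-methoxybenzoic acid | CCCCCCCc1cc(OC)cc(O)c1C(=O)O
F2 | step 4 | 2-heptyl-6-hydroxy-4-methoxybenzoic trifluoroacetic anhydride | CCCCCCCc1cc(OC)cc(O)c1C(=O)OC(=O)C(F)(F)F
F3 | step 3 | 5-heptylbenzene-1,3-diol | CCCCCCCc1cc(O)cc(O)c1
F4 | step 3 | (2-heptyl-4,6-dihydroxybenzylidene)dimethyliminium chloride | CCCCCCCc1cc(O)cc(O)c1C=[N+](C)C.[Cl-]
F5 | step 3 | 2-heptyl-4,6-dihydroxybenzaldehyde | CCCCCCCc1cc(O)cc(O)c1C=O
F6 | step 3 | 4-(allyloxy)-2-heptyl-6-hydroxybenzaldehyde | CCCCCCCc1cc(OCC=C)cc(O)c1C=O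
F7 | step 3 | 4-(allyloxy)-2-heptyl-6-methoxybenzaldehyde | CCCCCCCc1cc(OCC=C)cc(OC)c1C=O
F8 | step 2 | 1-heptyl-3,5-dimethoxybenzene | CCCCCCCc1cc(OC)cc(OC)c1
F9 | step 2 | (2-heptyl-4,6-dimethoxybenzylidene)dimethyliminium chloride | CCCCCCCc1cc(OC)cc(OC)c1C=[N+](C)C.[Cl-]
F10 | step 2 | 2-heptyl-4,6-dimethoxybenzaldehyde | CCCCCCCc1cc(OC)cc(OC)c1C=O
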